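**Retrosynthetic overview**
- The strategy rests on the hexa-1,5-dien-3-ol unit of the side chain. Carbinol C5' carries the C6'=C7' alkenyl group and is joined through C4'H2 to the E-C2'=C3'(CH3) olefin, which is the retron of a [2,3]-Wittig shift.
- First disconnection: coumarin C3–C1', by Pd-catalysed allylic alkylation of 4-hydroxycoumarin with the primary allylic carbonate of the C15 diol.
- Second disconnection: C4'–C5', by [2,3]-Wittig rearrangement of the geranyl ether of (R)-1-silyloxy-3-methylbut-3-en-2-ol. The C10 and C5 units are joined first through oxygen and then through carbon.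
- The ether stereocentre comes from Sharpless epoxidation of prenol, followed by epoxide-to-allylic-alcohol isomerisation.
- Rings: the benzopyranone bicycle is bought intact. The only ring made is the oxirane (step 1), which is opened again in step 3.

Key step: step 5

Assumption: primed locants C1'–C12' run along the side chain from the carbon bound to coumarin C3. The enantiomeric purity of the route is the purity set in step 1 and should be checked at alcohol 5 (chiral HPLC) before the key step.

**Step 1**
Reactants: 1 prenol (3-methylbut-2-en-1-ol)
Product: 2 (S)-(3,3-dimethyloxiran-2-yl)methanol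
Conditions: Ti(OiPr)4 (cat.), L-(+)-DIPT (cat.), anhydrous TBHP, 4 Å MS, CH2Cl2, −20 °C; non-aqueous work-up
Reagents that add atoms: tert-butyl hydroperoxide, CC(C)(C)OO
Why: Katsuki–Sharpless asymmetric epoxidation, in which the Ti/L-(+)-tartrate complex binds 1 and TBHP and delivers oxygen to the face that gives the 2S oxirane (the same sense as geraniol to its 2S,3S epoxide), while sieves and a water-free work-up protect the water-soluble, easily opened product.

**Step 2**
Reactants: 2 (S)-(3,3-dimethyloxiran-2-yl)methanol
Product: 3 (S)-tert-butyl[(3,3-dimethyloxiran-2-yl)methoxy]diphenylsilane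
Conditions: TBDPSCl, imidazole, CH2Cl2, 0 °C to rt
Reagents that add atoms: tert-butylchlorodiphenylsilane, CC(C)(C)[Si](Cl)(c1ccccc1)c1ccccc1
Why: Imidazole-promoted silylation of a primary alcohol, under base too mild for Payne rearrangement or epoxide opening, so the stereocentre is untouched.

**Step 3**
Reactants: 3 (S)-tert-butyl[(3,3-dimethyloxiran-2-yl)methoxy]diphenylsilane
Product: 5 (R)-1-(tert-butyldiphenylsilyloxy)-3-methylbut-3-en-2-ol, via diethylaluminium alkoxide 4 (not isolated)
Conditions: Et2AlCl, LiTMP (from TMP, n-BuLi), toluene, 0 °C; then aq Rochelle salt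
Reagents that add atoms: none
Why: Aluminium-amide (Yamamoto-type) epoxide-to-allylic-alcohol isomerisation, in which Al binds the oxirane oxygen and the hindered amide removes a syn methyl proton in a cyclic transition state, so only the tertiary C–O bond breaks, the secondary C–O centre keeps its spatial arrangement, and the descriptor changes from S to R only because CH2OSi now outranks the isopropenyl carbon.

**Step 4**
Reactants: 5 (R)-1-(tert-butyldiphenylsilyloxy)-3-methylbut-3-en-2-ol; 6 geranyl bromide
Product: 8 (R)-tert-butyl{2-[(2E)-3,7-dimethylocta-2,6-dienyloxy]-3-methylbut-3-enyloxy}diphenylsilane, via sodium alkoxide 7 (not isolated)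
Conditions: 5 and 6 premixed, NaH, n-Bu4NI (cat.), THF–DMF, 0 °C to rt
Reagents that add atoms: none
Why: Williamson ether synthesis by SN2 attack of alkoxide 7 on the primary allylic carbon of 6 (iodide catalysis), with the bromide already present when the base is added so that alkylation outruns 1,2-O-to-O silyl migration, and with neither the stereocentre nor the geranyl E-olefin involved.

**Step 5**
Reactants: 8 (R)-tert-butyl{2-[(2E)-3,7-dimethylocta-2,6-dienyloxy]-3-methylbut-3-enyloxy}diphenylsilane
Product: 11 (2E,5R,6E)-1-(tert-butyldiphenylsilyloxy)-3,7,11-trimethyldodeca-2,6,10-trien-5-ol, via α-lithiated geranyl ether 9 (not isolated), via lithium alkoxide 10 (not isolated)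
Conditions: s-BuLi, THF, −78 °C; then H2O
Reagents that add atoms: none
Why: s-BuLi should remove a geranyl O–CH2 proton (primary, unhindered, allylic and α-oxygenated) and not the methine on the other side of oxygen, which would give a tertiary carbanion and is screened by the 2-methyl group and the CH2OTBDPS arm, in line with the known preference of unsymmetrical bis-allylic ethers for metalation at the α-unsubstituted terminus. Carbanion 9 then undergoes a concerted suprafacial [2,3]-Wittig rearrangement through a five-membered envelope, in which its carbon bonds to the =CH2 terminus (new C4'–C5' bond) while the C2'–O bond breaks and the π bond moves to C2'=C3', so no ring is closed and the open-chain alkoxide 10 results. The closest known reaction type is the chirality-transferring [2,3]-Wittig rearrangement of enantioenriched secondary allylic ethers that carry an allyl- or propargyl-stabilised carbanion. C5' is the only new stereocentre and is controlled by the ether centre, which is destroyed in the process: a pseudo-equatorial CH2OTBDPS group fixes the oxygen-bearing face of the methallyl unit, and an exo geranyl alkenyl group, turned away from the C3' methyl with nothing on the CH2 terminus to oppose it, fixes the carbanion face, which together map (R)-8 onto (5R)-11. The same pseudo-equatorial placement gives the 2E olefin, and leakage through the pseudo-axial arrangement would give the 2Z isomer with the opposite carbinol configuration, a geometric isomer separable in principle that does not lower the enantiomeric purity of the E product. Working at −78 °C holds back [1,2]- and [1,4]-shifts, bond rotation within the geranyl anion (which keeps 6E) and attack on silicon.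

**Step 6**
Reactants: 11 (2E,5R,6E)-1-(tert-butyldiphenylsilyloxy)-3,7,11-trimethyldodeca-2,6,10-trien-5-ol
Product: 12 (2E,5R,6E)-3,7,11-trimethyldodeca-2,6,10-triene-1,5-diol
Conditions: TBAF, THF, 0 °C to rt
Reagents that add atoms: none
Why: Fluoride-driven Si–O cleavage in a non-acidic medium, which spares the ionisable allylic carbinol at C5' and all three olefins.

**Step 7**
Reactants: 12 (2E,5R,6E)-3,7,11-trimethyldodeca-2,6,10-triene-1,5-diol
Product: 13 (2E,5R,6E)-5-hydroxy-3,7,11-trimethyldodeca-2,6,10-trienyl methyl carbonate
Conditions: ClCO2Me (1.05 equiv), pyridine, CH2Cl2, −20 to 0 °C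
Reagents that add atoms: methyl chloroformate, COC(=O)Cl
Why: Chemoselective acylation, since the unhindered primary allylic hydroxyl should react with one equivalent of chloroformate at low temperature well ahead of the secondary carbinol flanked by C4'H2 and a trisubstituted alkene.

**Step 8**
Reactants: 13 (2E,5R,6E)-5-hydroxy-3,7,11-trimethyldodeca-2,6,10-trienyl methyl carbonate; 14 4-hydroxycoumarin
Product: 15 4-hydroxy-3-[(2E,5R,6E)-5-hydroxy-3,7,11-trimethyldodeca-2,6,10-trienyl]-2H-chromen-2-one (target CNP0250128.1)
Conditions: Pd(PPh3)4 (5 mol %), 14 in excess, THF, 25 to 45 °C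
Reagents that add atoms: none
Why: Tsuji–Trost allylic alkylation, in which Pd(0) ionises only the carbonate (the free C5' hydroxyl is no leaving group under neutral conditions), the methoxide released on decarboxylation deprotonates acidic 14, the soft enolate attacks the unsubstituted C1' terminus of the π-allyl unit, any O-allyl ether is re-ionised and funnelled to the C3 product, the 2E geometry should hold because syn/anti exchange at C3' would need a tertiary σ-palladium species, and C5' is not involved.

**Compound list**
1 | prenol | CC(C)=CCO | starting material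
2 | (S)-(3,3-dimethyloxiran-2-yl)methanol | CC1(C)[C@H](CO)O1 | intermediate
3 | (S)-tert-butyl[(3,3-dimethyloxiran-2-yl)methoxy]diphenylsilane | CC1(C)[C@H](CO[Si](c2ccccc2)(c2ccccc2)C(C)(C)C)O1 | intermediate
4 | diethylaluminium alkoxide of 5 (not isolated) | C=C(C)[C@H](CO[Si](c1ccccc1)(c1ccccc1)C(C)(C)C)O[Al](CC)CC | intermediate
5 | (R)-1-(tert-butyldiphenylsilyloxy)-3-methylbut-3-en-2-ol | C=C(C)[C@H](CO[Si](c1ccccc1)(c1ccccc1)C(C)(C)C)O | intermediate
6 | geranyl bromide | CC(C)=CCC/C(C)=C/CBr | starting material
7 | sodium alkoxide of 5 (not isolated) | C=C(C)[C@H](CO[Si](c1ccccc1)(c1ccccc1)C(C)(C)C)[O-].[Na+] | intermediate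
8 | (R)-geranyl ether of 5 | C=C(C)[C@H](CO[Si](c1ccccc1)(c1ccccc1)C(C)(C)C)OC/C=C(\C)CCC=C(C)C | intermediate
9 | α-lithiated geranyl ether (not isolated, C–Li centre undefined) | C=C(C)[C@H](CO[Si](c1ccccc1)(c1ccccc1)C(C)(C)C)OC([Li])/C=C(\C)CCC=C(C)C | intermediate
10 | lithium alkoxide of 11 (not isolated) | CC(C)=CCC/C(C)=C/[C@H]([O-])C/C(C)=C/CO[Si](c1ccccc1)(c1ccccc1)C(C)(C)C.[Li+] | intermediate
11 | (2E,5R,6E)-1-(tert-butyldiphenylsilyloxy)-3,7,11-trimethyldodeca-2,6,10-trien-5-ol | CC(C)=CCC/C(C)=C/[C@H](O)C/C(C)=C/CO[Si](c1ccccc1)(c1ccccc1)C(C)(C)C | intermediate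
12 | (2E,5R,6E)-3,7,11-trimethyldodeca-2,6,10-triene-1,5-diol | CC(C)=CCC/C(C)=C/[C@H](O)C/C(C)=C/CO | intermediate
13 | (2E,5R,6E)-5-hydroxy-3,7,11-trimethyldodeca-2,6,10-trienyl methyl carbonate | CC(C)=CCC/C(C)=C/[C@H](O)C/C(C)=C/COC(=O)OC | intermediate
14 | 4-hydroxycoumarin | O=c1cc(O)c2ccccc2o1 | starting material
15 | 4-hydroxy-3-[(2E,5R,6E)-5-hydroxy-3,7,11-trimethyldodeca-2,6,10-trienyl]-2H-chromen-2-one | CC(C)=CCC/C(C)=C/[C@H](O)C/C(C)=C/Cc1c(O)c2ccccc2oc1=O | target

**Totals**
- Total step count: 8.
- Longest linear sequence: 8 (from prenol). Geranyl bromide and 4-hydroxycoumarin enter as bought.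

**Steps most likely to fail**

1. **Step 5.**
   - Risks:
     - Metalation may occur at the methine on the other side of oxygen, followed by loss of silanolate.
     - A(1,2) strain with the C3' methyl may push the CH2OTBDPS group into the pseudo-axial position and erode E-selectivity. This tendency is well known for non-stabilised carbanions on 2-methylallyl systems.
     - Exo/endo discrimination of the alkenyl group may be imperfect, which would make chirality transfer incomplete.
   - Fallback: it keeps the sigmatropic C4'–C5' bond formation but uses a propargylic carbanion partner. Its CH2 is much more acidic, and E-selectivity and chirality transfer are best documented for this class. The C6'=C7' olefin is then built afterwards. The fallback sets out from 5. NaH and propargyl bromide give the propargyl ether F1. One equivalent of n-BuLi at −78 °C and alkylation of the acetylide with 5-bromo-2-methylpent-2-ene in THF–DMPU give the 7-methyloct-6-en-2-ynyl ether F2. n-BuLi in THF at −78 °C brings about the [2,3]-Wittig shift to the (5R)-propargylic alcohol F3. Alkoxide-directed trans-hydroalumination with Red-Al followed by iodine gives the (6Z)-7-iodo allylic alcohol F4. Me2CuLi then replaces iodine by methyl with retention of geometry. The methyl group ends up cis to the carbinol carbon (6E), and the route is rejoined at 11.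

2. **Step 4.**
   - Risk: base-induced 1,2-migration of the silyl group from the primary to the secondary oxygen in alkoxide 7 may precede alkylation, which would put the geranyl group on the wrong oxygen.
   - Fallback: it removes the migrating group from the etherification altogether and sets out from 2. TrCl, Et3N and DMAP give the trityl-protected epoxide F5. The aluminium-amide isomerisation of step 3 gives the trityl-protected allylic alcohol F6. NaH and 6 give the trityl-protected geranyl ether F7. Catalytic TsOH in MeOH–CH2Cl2 removes the trityl group at this stage, when no ionisable allylic carbinol is yet present, and gives the primary alcohol F8. TBDPSCl and imidazole then return to the route at 8.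

3. **Step 8.**
   - Risks: persistent O-allylation, attack at the substituted allyl terminus, a second allylation at C3, β-hydride loss from the π-allyl unit to a diene, and syn/anti isomerisation that would scramble the 2E olefin.
   - Fallback: it replaces π-allyl chemistry by direct SN2 displacement, which cannot transpose or isomerise the allyl unit, and sets out from 12. MsCl, LiCl and 2,4,6-collidine in DMF at 0 °C convert the primary hydroxyl through the primary mesylate F9, displaced in the same flask, into the allylic chloride F10. The lithium salt of 14 (LiOH, NaI cat., water–THF) is then alkylated. The protic medium and tight counter-ion bias this ambident enolate towards carbon. The acidic C3-alkylated product is separated from neutral O-alkyl and dialkyl material by base extraction, and the route is rejoined at 15.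

**Further compounds**
F1 | step 5 | (R)-tert-butyl[3-methyl-2-(prop-2-ynyloxy)but-3-enyloxy]diphenylsilane | C=C(C)[C@H](CO[Si](c1ccccc1)(c1ccccc1)C(C)(C)C)OCC#C
F2 | step 5 | (R)-tert-butyl[3-methyl-2-(7-methyloct-6-en-2-ynyloxy)but-3-enyloxy]diphenylsilane | C=C(C)[C@H](CO[Si](c1ccccc1)(c1ccccc1)C(C)(C)C)OCC#CCCC=C(C)C
F3 | step 5 | (2E,5R)-1-(tert-butyldiphenylsilyloxy)-3,11-dimethyldodeca-2,10-dien-6-yn-5-ol | CC(C)=CCCC#C[C@H](O)C/C(C)=C/CO[Si](c1ccccc1)(c1ccccc1)C(C)(C)C
F4 | step 5 | (2E,5R,6Z)-1-(tert-butyldiphenylsilyloxy)-7-iodo-3,11-dimethyldodeca-2,6,10-trien-5-ol | CC(C)=CCC/C(I)=C/[C@H](O)C/C(C)=C/CO[Si](c1ccccc1)(c1ccccc1)C(C)(C)C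
F5 | step 4 | (S)-2,2-dimethyl-3-(trityloxymethyl)oxirane | CC1(C)[C@H](COC(c2ccccc2)(c2ccccc2)c2ccccc2)O1
F6 | step 4 | (R)-3-methyl-1-(trityloxy)but-3-en-2-ol | C=C(C)[C@H](COC(c1ccccc1)(c1ccccc1)c1ccccc1)O
F7 | step 4 | (R)-geranyl ether of 3-methyl-1-(trityloxy)but-3-en-2-ol | C=C(C)[C@H](COC(c1ccccc1)(c1ccccc1)c1ccccc1)OC/C=C(\C)CCC=C(C)C
F8 | step 4 | (R)-2-[(2E)-3,7-dimethylocta-2,6-dienyloxy]-3-methylbut-3-en-1-ol | C=C(C)[C@H](CO)OC/C=C(\C)CCC=C(C)C
F9 | step 8 | (2E,5R,6E)-5-hydroxy-3,7,11-trimethyldodeca-2,6,10-trienyl methanesulfonate | CC(C)=CCC/C(C)=C/[C@H](O)C/C(C)=C/COS(C)(=O)=O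
F10 | step 8 | (2E,5R,6E)-1-chloro-3,7,11-trimethyldodeca-2,6,10-trien-5-ol | CC(C)=CCC/C(C)=C/[C@H](O)C/C(C)=C/CCl
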